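## Retrosynthetic overview

- The target is (2E,6E,10E)-geranylgeranyl acetate plus one molecule of water: a single proton-initiated cascade forms C4–C5, C9–C10 and C8–O and sets C5, C10, C9 and C8.
- Ring order inside that cascade: ring A closes first, ring B second, and water caps C8 last.
- Geranylgeranyl acetate comes from a C18 terminal alkyne by E-selective methylalumination, formaldehyde capture and acetylation in one flask.
- The alkyne comes from (5E,9E)-farnesylacetone by methyl ketone to alkyne conversion.

Assumption: 1 is bought as the isomerically pure (5E,9E) compound, and the (S,S) acid of step 3 is taken to be the antipode that folds the chain into the 10S series (the sense that gives (−)-ambrox from homofarnesol); if the first run shows the opposite sense, the (R,R) acid is used with nothing else changed.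

## Route

Step 1
Reactants: 1 (5E,9E)-farnesylacetone
Product: 4 (5E,9E)-6,10,14-trimethylpentadeca-5,9,13-trien-1-yne, via lithium enolate 2 (not isolated), via enol phosphate 3 (not isolated)
Conditions: LiN(i-Pr)2 (1.1 equiv), THF, −78 °C; ClP(O)(OEt)2 (1.1 equiv), −78 °C → rt; LiN(i-Pr)2 (2.3 equiv), −78 °C → rt; aq. NH4Cl
Reagents that add atoms: none
Why: Negishi methyl-ketone-to-alkyne conversion: kinetic deprotonation at the methyl group, O-phosphorylation, then base-induced elimination of diethyl phosphate from the terminal enol phosphate, with the isolated E alkenes untouched and no stereocentre formed.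

Step 2
Reactants: 4 (5E,9E)-6,10,14-trimethylpentadeca-5,9,13-trien-1-yne
Product: 8 (2E,6E,10E)-geranylgeranyl acetate, via alkenylalane 5 (not isolated), via lithium alkenylaluminate 6 (not isolated), via lithium alkoxyaluminate 7 (not isolated)
Conditions: Me3Al (2 equiv), Cp2ZrCl2 (0.25 equiv), ClCH2CH2Cl, rt; volatiles removed; n-BuLi (1 equiv), hexane–THF, −78 → 0 °C; (CH2O)n (3 equiv), rt; then Ac2O (5 equiv), pyridine, DMAP (0.1 equiv), 0 °C → rt; aq. NH4Cl
Reagents that add atoms: trimethylaluminium, C[Al](C)C; paraformaldehyde (reacts as formaldehyde), C=O; acetic anhydride, CC(=O)OC(C)=O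
Why: Negishi zirconium-catalysed carboalumination adds CH3–Al syn across the terminal alkyne (CH3 to the internal carbon) and so fixes the 2E alkene, the butyl ate complex transfers the alkenyl group to formaldehyde with retention, and the aluminium alkoxide is O-acetylated in the same flask as in reductive acetylations; no stereocentre is formed.

Step 3
Reactants: 8 (2E,6E,10E)-geranylgeranyl acetate
Product: 10 (13E)-8α-hydroxylabd-13-en-15-yl acetate, via labd-13-en-8-yl cation 9 (not isolated)
Conditions: (S,S)-IDPi acid HN[P(=NSO2CF3)(O2C20H10Ar2)]2 (O2C20H10Ar2 = 3,3′-Ar2-1,1′-binaphthalene-2,2′-diolate, Ar = 3,5-(CF3)2C6H3; C74H33F30N3O8P2S2) (5 mol %), H2O (3 equiv), (CF3)3COH, 0 °C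
Reagents that add atoms: water, O
Why: Proposed new method: the confined strong chiral acid protonates the terminal isopropylidene alkene of the chair–chair folded chain, anti additions across the two E alkenes close ring A (C4–C5) and then ring B (C9–C10) so that the trans fusion (5α-H, 10β-CH3) and 9α-H follow from the alkene geometries, the tertiary C8 cation 9 held as an ion pair with the chiral anion is captured by water anti to the new C9–C10 bond on the equatorial α face (8α-OH, 8β-CH3), the 13,14-alkene stays out because the allylic acetoxy group lowers its nucleophilicity, and the absolute sense is fixed by the catalyst in a net addition of one H2O with no by-product; the closest known reaction types are the confined-acid-catalysed asymmetric bicyclization of (3E,7E)-homofarnesol to (−)-ambrox (same C5/C8/C9/C10 configuration) and the water-terminated enzymatic bicyclization of geranylgeranyl diphosphate to 8α-hydroxycopalyl diphosphate.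

## Compound list

1 | (5E,9E)-6,10,14-trimethylpentadeca-5,9,13-trien-2-one ((E,E)-farnesylacetone) | CC(=O)CC/C=C(\C)CC/C=C(\C)CCC=C(C)C | starting material
2 | lithium (5E,9E)-6,10,14-trimethylpentadeca-1,5,9,13-tetraen-2-olate (kinetic enolate) | [Li+].[O-]C(=C)CC/C=C(\C)CC/C=C(\C)CCC=C(C)C | intermediate
3 | diethyl (5E,9E)-6,10,14-trimethylpentadeca-1,5,9,13-tetraen-2-yl phosphate | CCOP(=O)(OCC)OC(=C)CC/C=C(\C)CC/C=C(\C)CCC=C(C)C | intermediate
4 | (5E,9E)-6,10,14-trimethylpentadeca-5,9,13-trien-1-yne | C#CCC/C=C(\C)CC/C=C(\C)CCC=C(C)C | intermediate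
5 | dimethyl[(1E,5E,9E)-2,6,10,14-tetramethylpentadeca-1,5,9,13-tetraen-1-yl]alane | C[Al](C)/C=C(\C)CC/C=C(\C)CC/C=C(\C)CCC=C(C)C | intermediate
6 | lithium butyl(dimethyl)[(1E,5E,9E)-2,6,10,14-tetramethylpentadeca-1,5,9,13-tetraen-1-yl]aluminate | [Li+].CCCC[Al-](C)(C)/C=C(\C)CC/C=C(\C)CC/C=C(\C)CCC=C(C)C | intermediate
7 | lithium butyl(dimethyl)[(2E,6E,10E)-3,7,11,15-tetramethylhexadeca-2,6,10,14-tetraen-1-olato]aluminate | [Li+].CCCC[Al-](C)(C)OC/C=C(\C)CC/C=C(\C)CC/C=C(\C)CCC=C(C)C | intermediate
8 | (2E,6E,10E)-3,7,11,15-tetramethylhexadeca-2,6,10,14-tetraen-1-yl acetate (geranylgeranyl acetate) | CC(=O)OC/C=C(\C)CC/C=C(\C)CC/C=C(\C)CCC=C(C)C | intermediate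
9 | (13E)-15-acetoxylabd-13-en-8-yl cation (trans-decalin, 5α-H, 9α-H, 10β-CH3, planar C8) | CC(=O)OC/C=C(\C)CC[C@@H]1[C@@]2(C)CCCC(C)(C)[C@@H]2CC[C+]1C | intermediate
10 | (13E)-8α-hydroxylabd-13-en-15-yl acetate = (2E)-5-[(1R,2R,4aS,8aS)-2-hydroxy-2,5,5,8a-tetramethyldecahydronaphthalen-1-yl]-3-methylpent-2-en-1-yl acetate | CC(=O)OC/C=C(\C)CC[C@@H]1[C@@]2(C)CCCC(C)(C)[C@@H]2CC[C@@]1(C)O | target

Total step count: 3. Longest linear sequence: 3.

## Steps most likely to fail, with fallbacks

Step 3 is the most likely to fail. The C8 cation can lose a proton to give labdadienyl acetates or be captured by the 13,14-alkene to close a third ring. The acid can also hydrate an alkene without cyclization or ionize the allylic acetate, and the enantioselectivity is untested for a water-terminated cascade. The fallback sets out from 1 and comes back at 10. It replaces water capture by intramolecular capture with the ketone oxygen, which is closer to the known hydroxyl-terminated case.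
- Ketone 1 is treated with the same IDPi acid in (CF3)3COH without water; the carbonyl oxygen traps the C8 cation and loss of a proton gives the enol ether (+)-sclareol oxide F1, with ring A, ring B and the dihydropyran formed together.
- Dilute aqueous HCl in THF opens it to 8α-hydroxy-14,15-dinorlabdan-13-one F2.
- Horner–Wadsworth–Emmons olefination with (EtO)2P(O)CH2CO2Et and NaH in THF gives ethyl (13E)-8α-hydroxylabd-13-en-15-oate F3 (E:Z about 4:1, E isomer separated by chromatography).
- i-Bu2AlH in CH2Cl2 at −78 °C gives (13E)-labd-13-ene-8α,15-diol F4.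
- Ac2O/pyridine at 0 °C acetylates only the primary allylic hydroxyl and gives 10.

Step 2 is the second risk. Carboalumination may stall with substoichiometric Cp2ZrCl2, alkenyl transfer to formaldehyde may be incomplete, and material may be lost in the in-flask acetylation. The fallback sets out from 4 and comes back at 8. It builds the trisubstituted alkene by hydroalumination, iodination and methyl coupling instead of carbometalation.
- n-BuLi then (CH2O)n in THF gives (6E,10E)-7,11,15-trimethylhexadeca-6,10,14-trien-2-yn-1-ol F5.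
- Trans-hydroalumination with NaAlH2(OCH2CH2OCH3)2 in THF followed by I2 at −78 °C gives (2Z,6E,10E)-3-iodo-7,11,15-trimethylhexadeca-2,6,10,14-tetraen-1-ol F6.
- Me2CuLi in Et2O at 0 °C replaces iodide with retention and gives (2E,6E,10E)-geranylgeraniol F7.
- Ac2O, pyridine and DMAP give 8.

Step 1 is the third risk. Incomplete kinetic control in the enolization gives the internal enol phosphate, and from it an allene or internal alkyne that is hard to remove. The fallback sets out from 1 and comes back at 8. It avoids the alkyne and reaches the allylic acetate by vinyl addition and a 1,3-acetate shift, at the cost of an E/Z separation.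
- CH2=CHMgBr in THF at 0 °C adds to the ketone and gives racemic (6E,10E)-geranyllinalool F8.
- Ac2O, Et3N and DMAP give (6E,10E)-geranyllinalyl acetate F9.
- PdCl2(MeCN)2 (5 mol %) in THF at rt moves the acetate to the primary terminus by a [3,3] shift; the 2E isomer 8 (major, about 2:1 over 2Z) is isolated on AgNO3-impregnated silica.

Further compounds
F1 | step 3 | (+)-sclareol oxide (8α,13-epoxy-14,15-dinorlabd-12-ene) | CC1=CC[C@@H]2[C@@]3(C)CCCC(C)(C)[C@@H]3CC[C@@]2(C)O1
F2 | step 3 | 8α-hydroxy-14,15-dinorlabdan-13-one | CC(=O)CC[C@@H]1[C@@]2(C)CCCC(C)(C)[C@@H]2CC[C@@]1(C)O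
F3 | step 3 | ethyl (13E)-8α-hydroxylabd-13-en-15-oate | CCOC(=O)/C=C(\C)CC[C@@H]1[C@@]2(C)CCCC(C)(C)[C@@H]2CC[C@@]1(C)O
F4 | step 3 | (13E)-labd-13-ene-8α,15-diol | OC/C=C(\C)CC[C@@H]1[C@@]2(C)CCCC(C)(C)[C@@H]2CC[C@@]1(C)O
F5 | step 2 | (6E,10E)-7,11,15-trimethylhexadeca-6,10,14-trien-2-yn-1-ol | OCC#CCC/C=C(\C)CC/C=C(\C)CCC=C(C)C
F6 | step 2 | (2Z,6E,10E)-3-iodo-7,11,15-trimethylhexadeca-2,6,10,14-tetraen-1-ol | OC/C=C(\I)CC/C=C(\C)CC/C=C(\C)CCC=C(C)C
F7 | step 2 | (2E,6E,10E)-geranylgeraniol | OC/C=C(\C)CC/C=C(\C)CC/C=C(\C)CCC=C(C)C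
F8 | step 1 | (6E,10E)-geranyllinalool (racemic at C3) | C=CC(C)(O)CC/C=C(\C)CC/C=C(\C)CCC=C(C)C
F9 | step 1 | (6E,10E)-geranyllinalyl acetate (racemic at C3) | C=CC(C)(OC(C)=O)CC/C=C(\C)CC/C=C(\C)CCC=C(C)C
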